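- In a one-step world, each bis adduct costs one starting material and two partners, so a count of turnovers gives a limit without any rate.
- This flask's 50.0% is the partner ceiling, the equivalents of partner divided by two, in percent of the starting material charged. Partner is the limiting reagent of that count.

common to all: starting material 1.5 M

| flask | partner | capture agent | remark | time |
|---|---|---|---|---|
| Thursday's | 0.67 equiv | 0.030 M | run made earlier |  |
| Wednesday's | 1.5 equiv | 0.030 M | run made earlier |  |
| flask | 1.00 equiv | 0.0300 M |  | 30 h |

| Thursday's: time / h | Thursday's: bis adduct / % | Wednesday's: time / h | Wednesday's: bis adduct / % |
|---|---|---|---|
| 2.50 | 10 | 2.50 | 28 |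
| 5.00 | 16 | 5.00 | 42 |
| 8.00 | 17 | 8.00 | 47 |
| 15.0 | 10 | 15.0 | 56 |
| 30.0 | 8 | 30.0 | 53 |

(readings scatter by 2 percentage points)

- percent here means starting material units held: one side product counts as two
- the earlier runs were read with a standard deviation of 2 percentage points
- steps that have been proposed: starting material + partner -> mono adduct; partner + mono adduct -> bis adduct; mono adduct + capture agent -> trapped intermediate; starting material + bis adduct -> side product; starting material -> decomposition product

- time up to 30 h at which bis adduct stands highest
- the amount of bis adduct, in percent of the starting material charged, at that time
- earliest time at which at least nineteen twentieths of that best amount are there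
- latest time at which they still are

- Thursday's run has a ceiling of 33.5% and reads 17% at its top, a share of 0.507.
- Wednesday's run has a ceiling of 75.0% and reads 56% at its top, a share of 0.747.
- My first way takes Thursday's share of this flask's ceiling and gives 25.4%.
- My second way draws a straight line between the two tops at this flask's equivalents and gives 32.5%. The two ways part by more than the scatter of 2 percentage points.
- The count shows which one cheats. A full ceiling spares 66.5% of the starting material on Thursday, 50.0% in this flask and 25.0% on Wednesday, so this flask stands less far from Thursday than from Wednesday.
- Thursday's readings fall to 8% by 30.0 h, while Wednesday's still read 53%. The line mixes a falling run with a holding one, so my reckoning stays with the first way.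
- The forecast says 29% at 12 h, open from 6.3 h to 28 h: “The window is therefore broad and may stay open to the time limit.”
- This flask gives 26.7% at 9.75 h, open from 6.50 h to 14.9 h.

    starting material + partner → mono adduct (k = 0.00337 M⁻¹ min⁻¹)
    partner + mono adduct → bis adduct (k = 0.00637 M⁻¹ min⁻¹)
    mono adduct + capture agent → trapped intermediate (k = 0.00704 M⁻¹ min⁻¹)
    starting material + bis adduct → side product (k = 0.00107 M⁻¹ min⁻¹)
    starting material → decomposition product (k = 5.74 × 10⁻⁶ min⁻¹)

- This flask reaches a share of 0.534 of its ceiling. The depletion of partner holds its highest amount down by the larger effect: the same run without that depletion reaches 83.2%, against 26.7%. The loss of starting material + bis adduct to side product is a part of the rest: the same run without that step reaches 37.4%. At 30.0 h, bis adduct in this flask is made at 0.0396 of the rate at which it is used up, with partner at 0.114% of its charge.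
- A flask with 0.250 equiv of partner has a ceiling of 12.5% and spares 87.5%, more than Thursday's run, so the count puts its share below Thursday's. That flask gives 2.52%, a share of 0.202.

(All runs come from a simulation for an exercise.)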